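The runs are simulated with made-up constants, noise included.

- Early on, in the first minute, I watched how fast VoYm appears in the closed flasks, and whether Zo already bears on it. These are the flasks, the readings and the questions:

| flask | Vo | Ym | Zo | remark | time |
|---|---|---|---|---|---|
| larch | 0.069 M | 0.0621 M | 0.0759 M | run made earlier |  |
| maple | 0.035 M | 0.0621 M | 0.0759 M | run made earlier |  |
| oak | 0.052 M | 0.0621 M | 0.0759 M | run made earlier |  |
| elm | 0.069 M | 0.0621 M | 0.11 M | run made earlier |  |
| Sunday's | 0.069 M | 0.0621 M | 0.0759 M | one stirred flow tank at steady state, fed with the mixture as stated, mean residence time 36.0 min |  |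
| Thursday's | 0.069 M | 0.0621 M (fed, over 12.0 min) | 0.0759 M | all but Ym at the start; Ym goes in evenly over 12.0 min, the run ends at 12 min | 12 min |
| Monday's | 0.069 M | 0.0621 M | 0.0759 M | everything together in a closed stirred flask, run for 12 min | 12 min |
| Saturday's | 0.069 M | 0.0621 M | 0.0759 M | one stirred flow tank at steady state, fed with the mixture as stated, mean residence time 12 min |  |

- larch (time / min: VoYm / %, ZoVoYm / %): 1.33: 13.8, 1.4; 3.00: 20.9, 1.8; 4.00: 24.2, 0; 6.00: 25.9, 1.0; 8.00: 30.5, 0
- maple (time / min: VoYm / %, ZoVoYm / %): 0.833: 12.7, 0; 1.33: 14.2, 0.7; 2.50: 21.2, 0; 5.00: 25.3, 1.3; 10.0: 29.9, 0.9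
- oak (time / min: VoYm / %, ZoVoYm / %): 2.00: 16.9, 0.3; 4.00: 24.0, 1.1; 6.00: 26.2, 0; 8.00: 29.0, 2.0; 10.0: 28.1, 1.9
- elm (time / min: VoYm / %, ZoVoYm / %): 0.833: 8.9, 0; 1.33: 12.5, 0; 2.50: 16.4, 0.8; 5.00: 19.6, 0.5; 10.0: 22.1, 0.5

(scatter of a reading: 1 percentage point)

1. the set-up with the highest amount of VoYm at the outlet or at the end, in percent of the Vo put in ("none" if the first two lie within 2 percentage points) (Sunday's / Thursday's / Monday's / Saturday's / none)
2. amount of VoYm at the outlet or at the end, in percent of the Vo put in, Sunday's
3. amount of VoYm at the outlet or at the end, in percent of the Vo put in, Thursday's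
4. amount of VoYm at the outlet or at the end, in percent of the Vo put in, Monday's
5. amount of VoYm at the outlet or at the end, in percent of the Vo put in, Saturday's

- the stated concentrations are those of everything mixed, before any reaction; amounts are the same in each set-up
- the feed brings no volume worth counting
- the earlier runs were made in a closed, stirred flask

- First instants: at 1.33 min, larch read 13.8% of VoYm, and elm, with more Zo and the same Vo and Ym, read 12.5% at the same time. That gap of 1.3 percentage points lies near the scatter of 1 point, so I held it only as a hint that Zo was at work from the start.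
- Middle: larch rose to 30.5% at 8.00 min, and oak's ZoVoYm read 1.9% at its last point. That VoYm took 0.0210 M of the Ym, which left 0.0411 M if nothing else touched it. So I supposed that Zo was taking Vo, by a path I could not see, in competition with Ym.
- End: I defined the rivalry number, a selectivity factor, as the VoYm made per Vo lost otherwise, times Zo over Ym. The last readings give 0.536 for larch and 0.503 for elm, each carrying the scatter of 1 point, so I kept their mean, 0.519.
- Sunday's tank: its 36.0 min is longer than larch's last reading at 8.00 min, but that does not make Vo react fully in a stirred tank, which runs at outlet concentrations; as a rough first assumption of my own, I counted all the Vo as reacted. The feed ratio gave a share of 29.8%. Putting that back into the outlet amounts gave 44.0%. Their mean, 36.9%, returned 37.0%, and I committed to that.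
- Thursday's flask: by 3.00 min, when larch stood at 20.9%, a quarter of the Ym was in. That ratio gave 9.60%, and a second round, with Zo halfway through its loss, gave 15.3%. So my best flask was Sunday's, and my figures differed from the forecast.
- The forecast gave 29%, 22.5%, 30% and 25.3% for Sunday's, Thursday's, Monday's and Saturday's, with best none, on the ground that “Zo competes by destroying Ym”.
- The flasks gave 37.7%, 15.0%, 30.9% and 28.7% in that order, so the best was Sunday's, and the forecast parts from them on Sunday's and Thursday's.

    Vo + Zo → VoZo (k = 0.110 M⁻¹ s⁻¹)
    Vo + Ym → VoYm (k = 0.0420 M⁻¹ s⁻¹)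
    Zo ⇌ Ve (K = 4.60, k = 0.00110 s⁻¹)
    Zo + VoYm → ZoVoYm (k = 0.00140 M⁻¹ s⁻¹)

- In the scheme, Monday's Vo has a half-life of 1.4 min by the path with Zo against 4.4 min by the path with Ym, and the half-life of VoYm on the path to ZoVoYm, 110 min, is long against the 12 min. Counted as I counted larch, with all Vo not turned into VoYm taken as lost, Monday's 30.9% gives a rivalry number of 0.546, beside the 0.519 carried from the earlier runs.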